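**Retrosynthetic overview**
1. Both cyclopentanol rings are opened last by a twofold intramolecular carbonyl-ene disconnection (cyclopentane C1–C2 bonds), giving a C2-symmetric bis(α-tetrahydropyranyl aldehyde).
2. Both bonds between the tetrahydropyran carbon next to oxygen and the aldehyde α-carbon are cut in one two-directional, organocatalytic asymmetric step: a (Z)-enol silane of 6-methylhept-5-enal adds to a bis(cyclic oxocarbenium) precursor, setting all four stereocenters from achiral material.
3. The (Z,Z)-diene core comes from a double Wittig reaction of a C4 bis-ylide with two molecules of 6-methoxydihydro-2H-pyran-3(4H)-one.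
4. Ring order: the tetrahydropyran rings are made first (Achmatowicz ring expansion of furfuryl alcohol) and carried intact; the two cyclopentane rings are closed in the final step.

Assumption: the IDPi enantiomer is taken to be the one that gives the (R)-configured tetrahydropyran carbon; the acetal carbons of 2, 3, 4 and 8 are stereorandom and are erased on ionization.

**Route**

Step 1
Reactants: 1 furfuryl alcohol
Product: 2 6-hydroxy-2H-pyran-3(6H)-one (racemic hemiacetal)
Conditions: NBS, NaHCO3, THF/H2O (4:1), 0 °C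
Reagents that add atoms: water, O
Why: Achmatowicz oxidative ring expansion; the furan is oxidized to the hydrated ene-dione, which recloses as the pyranone hemiacetal, and no lasting stereocenter is formed.

Step 2
Reactants: 2 6-hydroxy-2H-pyran-3(6H)-one
Product: 3 6-methoxy-2H-pyran-3(6H)-one (racemic)
Conditions: HC(OMe)3, BF3·OEt2 (cat.), Et2O, 0 °C
Reagents that add atoms: trimethyl orthoformate, COC(OC)OC
Why: Lewis acid-catalysed acetal exchange of the hemiacetal through the allyl-stabilized oxocarbenium ion makes the anomeric position stable to the strongly basic Wittig step.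

Step 3
Reactants: 3 6-methoxy-2H-pyran-3(6H)-one
Product: 4 6-methoxydihydro-2H-pyran-3(4H)-one (racemic)
Conditions: H2 (1 atm), Pd/C (10 wt %), EtOAc, rt
Reagents that add atoms: none
Why: Chemoselective heterogeneous hydrogenation of the enone C=C leaves the ketone and the acetal untouched.

Step 4
Reactants: 4 6-methoxydihydro-2H-pyran-3(4H)-one (2.3 equiv), 5 butane-1,4-diylbis(triphenylphosphonium) dibromide
Product: 8 (3Z,3'Z)-3,3'-(butane-1,4-diylidene)bis(6-methoxytetrahydro-2H-pyran) (acetal stereoisomer mixture), via bis-ylide 6 (not isolated), via mono-olefinated ylide 7 (not isolated)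
Conditions: KN(SiMe3)2 (2.0 equiv to 5), THF, 0 °C; then 4, −78 °C → rt
Reagents that add atoms: none
Why: Double Wittig olefination with a non-stabilized bis-ylide; the α-alkoxy ketone effect (Still-type Z-selective Wittig) places the new chain cis to the ring OCH2 group and so gives both Z-trisubstituted exocyclic alkenes.

Step 5
Reactants: 9 allyloxy-tert-butyldimethylsilane, 10 1-bromo-3-methylbut-2-ene (prenyl bromide)
Product: 12 (Z)-tert-butyldimethyl[(6-methylhepta-1,5-dien-1-yl)oxy]silane, via lithiated allyl silyl ether 11 (not isolated)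
Conditions: s-BuLi, THF/HMPA, −78 °C; then 10, −78 → −40 °C
Reagents that add atoms: none
Why: Metalation of the allyl silyl ether gives an oxygen-chelated (Z)-oxyallyl lithium (a homoenolate equivalent) whose γ-selective SN2 alkylation with prenyl bromide gives the (Z)-enol silane of 6-methylhept-5-enal directly.

Step 6
Reactants: 8 (3Z,3'Z)-3,3'-(butane-1,4-diylidene)bis(6-methoxytetrahydro-2H-pyran), 12 (Z)-tert-butyldimethyl[(6-methylhepta-1,5-dien-1-yl)oxy]silane (3 equiv)
Product: 14 (2R,2'R)-2,2'-[butane-1,4-diylidenebis((2R,5Z)-tetrahydro-2H-pyran-5-ylidene-2-yl)]bis(6-methylhept-5-enal), via mono-aldehyde mono-acetal 13 (not isolated)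
Conditions: IDPi (5 mol %, its enantiomer chosen for the (R)-configured ring carbon; BINOL-derived imidodiphosphorimidate, 3,3'-aryl = 3,5-(CF3)2C6H3, N-SO2CF3), toluene, −78 °C, 48 h; then Et3N
Reagents that add atoms: none
Why: Proposed new method: the IDPi acid is silylated in situ by 12 and this silylium-type catalyst removes methoxide from each acetal as TBSOMe; the non-stabilized cyclic oxocarbenium ion is held in the confined chiral IDPi anion, which leaves one face open (sets the ring carbon R), and the (Z)-enol silane adds through an open synclinal transition state with its homoprenyl chain turned away from the ring (sets the aldehyde α-carbon R, anti), after which silyl transfer from the O-silylated aldehyde regenerates the catalyst; the two ends react independently, so the C2-symmetric isomer is enriched in ee by statistical amplification; the closest known reactions are IDPi-catalysed additions of silyl ketene acetals to lactol acetates (one stereocenter) and IDPi-catalysed single aldolizations of aldehyde-derived enol silanes.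

Step 7
Reactants: 14 (2R,2'R)-2,2'-[butane-1,4-diylidenebis((2R,5Z)-tetrahydro-2H-pyran-5-ylidene-2-yl)]bis(6-methylhept-5-enal)
Product: 16 testudinariol A, via mono-cyclized hydroxy aldehyde 15 (not isolated)
Conditions: Me2AlCl (5 equiv), CH2Cl2, −78 → −30 °C; then H2O, 0 °C
Reagents that add atoms: none
Why: Twofold Lewis acid-promoted intramolecular carbonyl-ene cyclization of the 2-substituted 6-methylhept-5-enal units; the bicyclic transition state transfers a methyl hydrogen to the aluminium-bound oxygen on the same face (hydroxyl cis to isopropenyl) and keeps that bulky oxygen trans to the α-tetrahydropyranyl group, so each aldehyde α-stereocenter sets the carbinol carbon S and the isopropenyl carbon R.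

**Compound list**
1 | furfuryl alcohol | OCc1ccco1 | starting material
2 | 6-hydroxy-2H-pyran-3(6H)-one (racemic) | O=C1COC(O)C=C1 | intermediate
3 | 6-methoxy-2H-pyran-3(6H)-one (racemic) | COC1OCC(=O)C=C1 | intermediate
4 | 6-methoxydihydro-2H-pyran-3(4H)-one (racemic) | COC1CCC(=O)CO1 | intermediate
5 | butane-1,4-diylbis(triphenylphosphonium) dibromide | [Br-].[Br-].c1ccc(cc1)[P+](CCCC[P+](c1ccccc1)(c1ccccc1)c1ccccc1)(c1ccccc1)c1ccccc1 | starting material
6 | bis-ylide, butane-1,4-diylidenebis(triphenylphosphorane) | C(CC=P(c1ccccc1)(c1ccccc1)c1ccccc1)C=P(c1ccccc1)(c1ccccc1)c1ccccc1 | intermediate (not isolated)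
7 | mono-olefinated ylide, [(4Z)-4-(6-methoxytetrahydro-2H-pyran-3-ylidene)butylidene]triphenylphosphorane | COC1CC/C(=C/CCC=P(c2ccccc2)(c2ccccc2)c2ccccc2)CO1 | intermediate (not isolated)
8 | (3Z,3'Z)-3,3'-(butane-1,4-diylidene)bis(6-methoxytetrahydro-2H-pyran), acetal carbons stereorandom | COC1CC/C(=C/CC/C=C2/CCC(OC)OC2)CO1 | intermediate
9 | allyloxy-tert-butyldimethylsilane | C=CCO[Si](C)(C)C(C)(C)C | starting material
10 | 1-bromo-3-methylbut-2-ene (prenyl bromide) | CC(C)=CCBr | starting material
11 | lithiated allyl silyl ether, [1-(tert-butyldimethylsilyloxy)allyl]lithium | [Li]C(C=C)O[Si](C)(C)C(C)(C)C | intermediate (not isolated)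
12 | (Z)-tert-butyldimethyl[(6-methylhepta-1,5-dien-1-yl)oxy]silane | CC(C)=CCC/C=C\O[Si](C)(C)C(C)(C)C | intermediate
13 | mono-aldehyde mono-acetal: (2R)-2-[(2R,5Z)-5-{4-[(3Z)-6-methoxytetrahydro-2H-pyran-3-ylidene]butylidene}tetrahydro-2H-pyran-2-yl]-6-methylhept-5-enal | O=C[C@H](CCC=C(C)C)[C@H]1CC/C(=C/CC/C=C2/CCC(OC)OC2)CO1 | intermediate (not isolated)
14 | C2-symmetric dialdehyde: (2R,2'R)-2,2'-[butane-1,4-diylidenebis((2R,5Z)-tetrahydro-2H-pyran-5-ylidene-2-yl)]bis(6-methylhept-5-enal) | O=C[C@H](CCC=C(C)C)[C@H]1CC/C(=C/CC/C=C2/CC[C@H]([C@H](C=O)CCC=C(C)C)OC2)CO1 | intermediate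
15 | mono-cyclized hydroxy aldehyde (one cyclopentanol closed, other end still the aldehyde) | C=C(C)[C@H]1CC[C@H]([C@H]2CC/C(=C/CC/C=C3/CC[C@H]([C@H](C=O)CCC=C(C)C)OC3)CO2)[C@H]1O | intermediate (not isolated)
16 | testudinariol A: (1S,1'S,2R,2'R,5S,5'S)-5,5'-[butane-1,4-diylidenebis((2R,5Z)-tetrahydro-2H-pyran-5-ylidene-2-yl)]bis[2-(prop-1-en-2-yl)cyclopentan-1-ol] | C=C(C)[C@H]1CC[C@H]([C@H]2CC/C(=C/CC/C=C3/CC[C@H]([C@H]4CC[C@H](C(=C)C)[C@@H]4O)OC3)CO2)[C@H]1O | target

**Count and risks**
Total steps: 7. Longest linear sequence: 6 steps (1 → 2 → 3 → 4 → 8 → 14 → 16).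

Most likely to fail, in this order:

Step 6 (the proposed new reaction). The risks are anti/syn control at the two new vicinal centers, sluggish ionization of a methyl acetal, premature acid-induced cyclization of the product aldehyde, and a hard-to-separate unsymmetrical diastereomer if one end reacts with the wrong sense. The fallback sets out from 8 and comes back at 14, using known chemistry that sets only the ring stereocenter catalytically and the α-carbon by substrate control. Aqueous AcOH/THF hydrolyses both acetals to the bis-lactol (5Z,5'Z)-5,5'-(butane-1,4-diylidene)bis(tetrahydro-2H-pyran-2-ol) F1. Ac2O, Et3N and DMAP give the bis(lactol acetate) (5Z,5'Z)-5,5'-(butane-1,4-diylidene)bis(tetrahydro-2H-pyran-2-yl) diacetate F2. The established IDPi-catalysed addition of tert-butyl[(1-methoxyvinyl)oxy]dimethylsilane to lactol acetates gives the diester dimethyl 2,2'-[butane-1,4-diylidenebis((2R,5Z)-tetrahydro-2H-pyran-5-ylidene-2-yl)]diacetate F3. Double enolization with LiN(i-Pr)2 (THF/DMPU, −78 °C) and alkylation with 5-iodo-2-methylpent-2-ene, through the lithium chelate between enolate and ring oxygen (Fráter–Seebach-type anti alkylation), give the bis-alkylated diester dimethyl (2R,2'R)-2,2'-[butane-1,4-diylidenebis((2R,5Z)-tetrahydro-2H-pyran-5-ylidene-2-yl)]bis(6-methylhept-5-enoate) F4. i-Bu2AlH (toluene, −78 °C) then reduces both esters to the dialdehyde 14.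

Step 4. The Z-directing α-alkoxy effect is secure for acyclic ketones but unproven for the cyclic ketone 4, and enolization or mono-olefination may cut the yield. The fallback sets out from 5 (through bis-ylide 6) and comes back at 8, moving the olefination to an acyclic α-silyloxy ketone. Purchased [2-(1,3-dioxolan-2-yl)ethyl]magnesium bromide is added to purchased 2-[(tert-butyldimethylsilyl)oxy]-N-methoxy-N-methylacetamide to give 1-[(tert-butyldimethylsilyl)oxy]-4-(1,3-dioxolan-2-yl)butan-2-one F5. The Still–Wittig reaction of F5 with 6 (THF, −78 °C) gives 2,2'-[(3Z,7Z)-3,8-bis({[tert-butyl(dimethyl)silyl]oxy}methyl)deca-3,7-diene-1,10-diyl]bis(1,3-dioxolane) F6. CSA in MeOH removes both silyl groups and transacetalizes, closing both rings to the bis(methyl acetal) 8.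

Step 7. Two ring closures must both give the cis-hydroxyl/isopropenyl, trans-tetrahydropyranyl isomer, and the bis(allylic ether) diene must survive the Lewis acid. The fallback sets out from 4 and comes back at 16, changing the two-directional end game into a convergent one. The step 6 reaction is run on monomeric 4 with 12 to give the keto aldehyde (2R)-6-methyl-2-[(2R)-5-oxotetrahydro-2H-pyran-2-yl]hept-5-enal F7. Me2AlCl then closes a single ring to the hydroxy ketone (6R)-6-[(1S,2S,3R)-2-hydroxy-3-(prop-1-en-2-yl)cyclopentyl]dihydro-2H-pyran-3(4H)-one F8, which can be freed of diastereomers at half size. Two equivalents of F8 (hydroxyl first deprotonated with KN(SiMe3)2) are joined by the double Z-selective Wittig reaction with 6 to give 16.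

**Further compounds**
F1 | step 6 | (5Z,5'Z)-5,5'-(butane-1,4-diylidene)bis(tetrahydro-2H-pyran-2-ol) | OC1CC/C(=C/CC/C=C2/CCC(O)OC2)CO1
F2 | step 6 | (5Z,5'Z)-5,5'-(butane-1,4-diylidene)bis(tetrahydro-2H-pyran-2-yl) diacetate | CC(=O)OC1CC/C(=C/CC/C=C2/CCC(OC(C)=O)OC2)CO1
F3 | step 6 | dimethyl 2,2'-[butane-1,4-diylidenebis((2R,5Z)-tetrahydro-2H-pyran-5-ylidene-2-yl)]diacetate | COC(=O)C[C@H]1CC/C(=C/CC/C=C2/CC[C@H](CC(=O)OC)OC2)CO1
F4 | step 6 | dimethyl (2R,2'R)-2,2'-[butane-1,4-diylidenebis((2R,5Z)-tetrahydro-2H-pyran-5-ylidene-2-yl)]bis(6-methylhept-5-enoate) | COC(=O)[C@H](CCC=C(C)C)[C@H]1CC/C(=C/CC/C=C2/CC[C@H]([C@H](C(=O)OC)CCC=C(C)C)OC2)CO1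
F5 | step 4 | 1-[(tert-butyldimethylsilyl)oxy]-4-(1,3-dioxolan-2-yl)butan-2-one | CC(C)(C)[Si](C)(C)OCC(=O)CCC1OCCO1
F6 | step 4 | 2,2'-[(3Z,7Z)-3,8-bis({[tert-butyl(dimethyl)silyl]oxy}methyl)deca-3,7-diene-1,10-diyl]bis(1,3-dioxolane) | CC(C)(C)[Si](C)(C)OC/C(CCC1OCCO1)=C\CC/C=C(/CCC1OCCO1)CO[Si](C)(C)C(C)(C)C
F7 | step 7 | (2R)-6-methyl-2-[(2R)-5-oxotetrahydro-2H-pyran-2-yl]hept-5-enal | O=C[C@H](CCC=C(C)C)[C@H]1CCC(=O)CO1
F8 | step 7 | (6R)-6-[(1S,2S,3R)-2-hydroxy-3-(prop-1-en-2-yl)cyclopentyl]dihydro-2H-pyran-3(4H)-one | C=C(C)[C@H]1CC[C@H]([C@H]2CCC(=O)CO2)[C@H]1O
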